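## Retrosynthetic overview

1. The target comes from fluoride deprotection of its bis-protected form, made by Suzuki alkenylation at C6 of an aryl iodide that arises by ipso-iodination of a C6 trimethylsilyl chromone.
2. The strategy rests on ring A (C4a, C5, C6, C7, C8, C8a; flavone numbering) with its contiguous C5–OH, C6–alkenyl, C7–OMe and unsubstituted C8. A ketene–ynol ether benzannulation of a C8a diazoacetyl pyranone with 1-methoxy-2-(trimethylsilyl)ethyne forms C8–C8a, C7–C8, C5–C6 and C4a–C5 in one step.
3. The diazoketone comes from the pyranone C8a ester, made by acid cyclodehydration of a triketo ester that is built by C-acetylation and oxalate Claisen condensation on a 1-benzoxepin-5-one.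
4. The benzoxepinone comes from 7-exo opening of a Shi epoxide by the ring B phenoxide (inversion sets the R centre), after dianion prenylation of 2,4-dihydroxyacetophenone.
5. Ring order: ring B (bought), oxepine, ring C (pyranone), ring A.

Key step: step 13

## Remarks and assumptions

- Abbreviations: SEM-oxy = [2-(trimethylsilyl)ethoxy]methoxy; TBS-oxy = (tert-butyldimethylsilyl)oxy.
- Protecting groups: the ring B phenol is carried as its SEM ether and the tertiary alcohol as its TBS ether. Both survive enolate chemistry and catalytic acid, and both fall to fluoride, so no acid touches the alkenyl chromone at the end.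
- "Core P" is the ring B–oxepine–pyranone tricycle with flavone locants. The 4-pyranone is O1, C2, C3, C4(=O), C4a–H, C8a. C2 is bonded to C1′ of ring B (SEM-oxy at C4′), C3 to the oxepine CH2. The oxepine is completed by CH2–(R)-CH[C(CH3)2(TBS-oxy)]–O–C2′. The one-carbon substituent sits on C8a.
- Assumption: the L-series enantiomer of the Shi ketone and 1-acetylbenzotriazole are purchasable.
- Stereochemical remark: the target centre is R. Phenoxide opening inverts the epoxide carbon with unchanged CIP ranking, so the (S)-epoxide is needed. By the spiro transition-state model the D-fructose-derived ketone should give the (R)-epoxide of an R–CH=C(CH3)2 alkene, hence the L-series ketone is used.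

## Route

Step 1
Reactants: 1 2,4-dihydroxyacetophenone
Product: 2 1-[2-hydroxy-4-(SEM-oxy)phenyl]ethan-1-one
Conditions: SEMCl (1.05 equiv), iPr2NEt, CH2Cl2, 0 °C → rt
Reagents that add atoms: 2-(trimethylsilyl)ethoxymethyl chloride, C[Si](C)(C)CCOCCl
Why: The 2-OH is hydrogen-bonded to the acetyl carbonyl and far less nucleophilic, so Williamson-type O-alkylation should occur at the 4-OH only.

Step 2
Reactants: 2 1-[2-hydroxy-4-(SEM-oxy)phenyl]ethan-1-one; 3 1-bromo-3-methylbut-2-ene
Product: 4 1-[2-hydroxy-4-(SEM-oxy)phenyl]-5-methylhex-4-en-1-one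
Conditions: LiN(iPr)2 (2.2 equiv), THF, −78 → 0 °C; then 3 (0.95 equiv), −78 → 0 °C; aq. NH4Cl
Reagents that add atoms: none
Why: Two equivalents of amide base give the phenoxide–enolate dianion, whose carbon terminus is the more nucleophilic site, so enolate C-alkylation by the allylic bromide should give the homoprenyl ketone; a slight deficit of bromide limits dialkylation.

Step 3
Reactants: 4 1-[2-hydroxy-4-(SEM-oxy)phenyl]-5-methylhex-4-en-1-one
Product: 5 2-(5-methylhex-4-enoyl)-5-(SEM-oxy)phenyl 2,2-dimethylpropanoate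
Conditions: pivaloyl chloride, Et3N, 4-(dimethylamino)pyridine (cat.), CH2Cl2, 0 °C → rt
Reagents that add atoms: pivaloyl chloride, CC(C)(C)C(=O)Cl
Why: Nucleophile-catalysed O-acylation caps the phenol so that it is neither ionised nor oxidised during the epoxidation, and the hindered ester is later removed by mild methanolysis.

Step 4
Reactants: 5 2-(5-methylhex-4-enoyl)-5-(SEM-oxy)phenyl 2,2-dimethylpropanoate
Product: 6 2-{3-[(2S)-3,3-dimethyloxiran-2-yl]propanoyl}-5-(SEM-oxy)phenyl 2,2-dimethylpropanoate
Conditions: 1,2:4,5-di-O-isopropylidene-β-L-erythro-2,3-hexodiulo-2,6-pyranose (0.3 equiv), Oxone (2KHSO5·KHSO4·K2SO4), K2CO3, Bu4NHSO4, MeCN/CH2(OMe)2, aq. Na2B4O7/Na2EDTA buffer, 0 °C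
Reagents that add atoms: potassium peroxymonosulfate, [K+].[O-]S(=O)(=O)OO
Why: Shi epoxidation of the trisubstituted alkene by the chiral dioxirane through a spiro transition state; the L-series ketone should deliver oxygen to the face that gives the (S)-epoxide, and the aryl ketone and acylated arene are inert to the dioxirane.

Step 5
Reactants: 6 2-{3-[(2S)-3,3-dimethyloxiran-2-yl]propanoyl}-5-(SEM-oxy)phenyl 2,2-dimethylpropanoate
Product: 8 (2R)-2-(2-hydroxypropan-2-yl)-8-(SEM-oxy)-3,4-dihydro-1-benzoxepin-5(2H)-one, via epoxy phenol 7 (not isolated)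
Conditions: K2CO3, MeOH, 25 °C then 50 °C
Reagents that add atoms: none
Why: Methanolysis frees the phenoxide, which should open the epoxide at its less substituted carbon in a 7-exo-tet SN2 reaction (base-mediated phenoxide–epoxide cyclisation), the inversion turning the (S)-epoxide carbon into the (R)-aryloxy centre; enolisation is suppressed because the carbonyl is part of a vinylogous carboxylate.

Step 6
Reactants: 8 (2R)-2-(2-hydroxypropan-2-yl)-8-(SEM-oxy)-3,4-dihydro-1-benzoxepin-5(2H)-one
Product: 9 (2R)-2-[2-(TBS-oxy)propan-2-yl]-8-(SEM-oxy)-3,4-dihydro-1-benzoxepin-5(2H)-one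
Conditions: tBuMe2SiOTf, 2,6-lutidine, CH2Cl2, −78 → 0 °C
Reagents that add atoms: tert-butyldimethylsilyl trifluoromethanesulfonate, CC(C)(C)[Si](C)(C)OS(=O)(=O)C(F)(F)F
Why: Silyl triflate with a hindered pyridine base silylates tertiary alcohols, and the weak base should not enolise the aryl ketone at low temperature.

Step 7
Reactants: 9 (2R)-2-[2-(TBS-oxy)propan-2-yl]-8-(SEM-oxy)-3,4-dihydro-1-benzoxepin-5(2H)-one; 10 1-acetyl-1H-benzotriazole
Product: 11 (2R)-4-acetyl-2-[2-(TBS-oxy)propan-2-yl]-8-(SEM-oxy)-3,4-dihydro-1-benzoxepin-5(2H)-one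
Conditions: LiN(SiMe3)2 (2 equiv), THF, −78 °C; then 10, −78 → 0 °C; aq. NH4Cl
Reagents that add atoms: none
Why: The ketone has one enolisable position (C4) and lithium enolates are C-acylated by N-acylbenzotriazoles (crossed Claisen-type acylation); the second equivalent of base takes up the acidic diketone proton, and the new C4 centre is labile and irrelevant.

Step 8
Reactants: 11 (2R)-4-acetyl-2-[2-(TBS-oxy)propan-2-yl]-8-(SEM-oxy)-3,4-dihydro-1-benzoxepin-5(2H)-one; 12 diethyl oxalate
Product: 13 ethyl 2,4-dioxo-4-{(2R)-5-oxo-2-[2-(TBS-oxy)propan-2-yl]-8-(SEM-oxy)-2,3,4,5-tetrahydro-1-benzoxepin-4-yl}butanoate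
Conditions: LiN(iPr)2 (2.5 equiv), THF, −78 → 0 °C; then 12, −78 °C → rt; aq. NH4Cl
Reagents that add atoms: none
Why: The 1,3-diketone dianion should react at its terminal methyl-derived carbon with the non-enolisable oxalate (Claisen condensation of a β-diketone dianion) to give the 1,3,5-tricarbonyl chain with the ester at its end.

Step 9
Reactants: 13 ethyl 2,4-dioxo-4-{(2R)-5-oxo-2-[2-(TBS-oxy)propan-2-yl]-8-(SEM-oxy)-2,3,4,5-tetrahydro-1-benzoxepin-4-yl}butanoate
Product: 14 core P with CO2Et at C8a (pyranone ethyl ester)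
Conditions: TsOH·H2O (0.1 equiv), toluene, 4 Å molecular sieves, 80 °C
Reagents that add atoms: none
Why: Acid-catalysed cyclodehydration of a 1,3,5-tricarbonyl compound to a 4-pyranone (an enol oxygen adds to the remote carbonyl and water is lost) closes ring C; catalytic acid in an aprotic solvent should leave the tertiary TBS ether and the aryl SEM ether intact.

Step 10
Reactants: 14 core P with CO2Et at C8a
Product: 15 core P with CO2H at C8a (pyranone acid)
Conditions: LiOH·H2O (1.5 equiv), THF/H2O, 0 °C; then cold 0.5 M HCl to pH 3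
Reagents that add atoms: lithium hydroxide, [Li+].[OH-]
Why: Saponification of the activated ester on the electron-poor pyranone carbon should be faster at 0 °C than hydroxide addition to the ring, and both protecting groups are base-stable.

Step 11
Reactants: 15 core P with CO2H at C8a
Product: 17 core P with C(=O)CHN2 at C8a (diazoketone), via acid chloride 16 (not isolated)
Conditions: Me2C=C(Cl)NMe2 (1.05 equiv), CH2Cl2, 0 °C → rt; then Me3SiCHN2 (2 equiv), MeCN/THF, 0 °C → rt
Reagents that add atoms: trimethylsilyldiazomethane, C[Si](C)(C)C=[N+]=[N-]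
Why: The chloroenamine forms the acid chloride without releasing HCl, and acylation of the silyl diazoalkane followed by loss of Me3SiCl (Arndt–Eistert-type diazoketone synthesis) should give the diazomethyl ketone.

Step 12
Reactants: 18 2-chloro-1,1-dimethoxyethane
Product: 20 1-methoxy-2-(trimethylsilyl)ethyne, via lithium methoxyacetylide 19 (not isolated)
Conditions: LiNEt2 (3.1 equiv), THF, 0 °C; then Me3SiCl, −78 °C → rt; distillation
Reagents that add atoms: chlorotrimethylsilane, C[Si](C)(C)Cl
Why: The amide base removes methanol and then HCl from the chloroacetal (double elimination) and deprotonates the methoxyethyne formed, and the acetylide is silylated on carbon.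

Step 13
Reactants: 17 core P with C(=O)CHN2 at C8a; 20 1-methoxy-2-(trimethylsilyl)ethyne
Product: 25 5-hydroxy-7-methoxy-6-(trimethylsilyl)chromone whose C2 is bonded to C1′ of ring B (4′-SEM-oxy) and whose C3 carries the (R)-oxepine CH2–CH[C(CH3)2(TBS-oxy)]–O–C2′, via pyranonylketene 21 (not isolated), via cyclobutenone 22 (not isolated), via dienylketene 23 (not isolated), via cyclohexadienone 24 (not isolated)
Conditions: 20 (3 equiv), degassed ClCH2CH2Cl, hν (440 nm LED), 25 °C; then 80 °C
Reagents that add atoms: none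
Why: Visible light, absorbed by the diazo chromophore and not by the aryl pyranone, should trigger Wolff rearrangement of 17 to ketene 21, in which C8a has moved to the former diazo carbon (future C8), and the ketene should add to ynol ether 20 in a regioselective (2+2) cycloaddition, its carbonyl carbon bonding to the nucleophilic silyl-bearing alkyne carbon, to give cyclobutenone 22. On heating, four-electron electrocyclic opening gives dienylketene 23, six-electron electrocyclisation onto C4a closes the six-membered ring A, and tautomerisation of dienone 24 gives the chelated C5 phenol. The closest known reaction type is the Danheiser benzannulation in its Wolff variant with alkoxyalkynes, which annulates benzene rings onto carbocyclic and heteroaromatic unsaturated diazoketones; a 4-pyranonyl diazoketone is a new substrate for it. No stereocentre is formed and the oxepine centre is remote and untouched. The selectivity needed is regiochemical: the polarised ynol ether fixes OH at C5, silicon at C6 and OMe at C7, and closure can occur only at C4a, helped by the matched polarity of nucleophilic C4a and the electrophilic ketene carbon and by the weak aromaticity of the pyranone, while both hydroxyls are protected so that nothing traps the ketene.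

Step 14
Reactants: 25 6-(trimethylsilyl)chromone from step 13
Product: 26 the corresponding 5-hydroxy-6-iodo-7-methoxychromone (oxepine, TBS-oxy and SEM-oxy groups unchanged)
Conditions: ICl (1.05 equiv), CH2Cl2, −78 °C; aq. Na2S2O3
Reagents that add atoms: iodine monochloride, ClI
Why: Ipso-iododesilylation: attack at the silicon-bearing C6 is favoured by β-silicon stabilisation and two ortho oxygen donors and should outrun iodination at C8 or on ring B at low temperature.

Step 15
Reactants: 26 6-iodochromone from step 14; 27 (E)-3-methylbut-1-enylboronic acid pinacol ester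
Product: 28 the target carrying TBS on the tertiary alcohol and SEM on the ring B phenol
Conditions: Pd(OAc)2 (5 mol%), 2-dicyclohexylphosphino-2′,6′-dimethoxybiphenyl (10 mol%), K3PO4, THF/H2O, 60 °C
Reagents that add atoms: none
Why: Suzuki–Miyaura coupling with a bulky biarylphosphine tolerates the di-ortho-substituted aryl iodide and the free chelated phenol, and the E geometry of the alkenylboronate is retained.

Step 16
Reactants: 28 bis-protected target
Product: 29 target CNP0216454.1
Conditions: Bu4NF (8 equiv), THF/DMPU, 60 °C; aq. NH4Cl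
Reagents that add atoms: none
Why: Fluoride-mediated desilylation cleaves the tertiary silyl ether and, by attack on silicon and fragmentation with loss of ethene and formaldehyde, the aryl SEM ether; the non-acidic medium should spare the electron-rich aryl alkene and the tertiary alcohol, and the stereocentre is not involved.

## Compound list

1 | 2,4-dihydroxyacetophenone | CC(=O)c1ccc(O)cc1O | starting material
2 | 1-[2-hydroxy-4-(SEM-oxy)phenyl]ethan-1-one | CC(=O)c1ccc(OCOCC[Si](C)(C)C)cc1O | intermediate
3 | 1-bromo-3-methylbut-2-ene | CC(C)=CCBr | starting material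
4 | 1-[2-hydroxy-4-(SEM-oxy)phenyl]-5-methylhex-4-en-1-one | CC(C)=CCCC(=O)c1ccc(OCOCC[Si](C)(C)C)cc1O | intermediate
5 | 2-(5-methylhex-4-enoyl)-5-(SEM-oxy)phenyl 2,2-dimethylpropanoate | CC(C)=CCCC(=O)c1ccc(OCOCC[Si](C)(C)C)cc1OC(=O)C(C)(C)C | intermediate
6 | 2-{3-[(2S)-3,3-dimethyloxiran-2-yl]propanoyl}-5-(SEM-oxy)phenyl 2,2-dimethylpropanoate | CC1(C)O[C@H]1CCC(=O)c1ccc(OCOCC[Si](C)(C)C)cc1OC(=O)C(C)(C)C | intermediate
7 | 3-[(2S)-3,3-dimethyloxiran-2-yl]-1-[2-hydroxy-4-(SEM-oxy)phenyl]propan-1-one | CC1(C)O[C@H]1CCC(=O)c1ccc(OCOCC[Si](C)(C)C)cc1O | intermediate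
8 | (2R)-2-(2-hydroxypropan-2-yl)-8-(SEM-oxy)-3,4-dihydro-1-benzoxepin-5(2H)-one | O=C1CC[C@H](C(C)(C)O)Oc2cc(OCOCC[Si](C)(C)C)ccc12 | intermediate
9 | (2R)-2-[2-(TBS-oxy)propan-2-yl]-8-(SEM-oxy)-3,4-dihydro-1-benzoxepin-5(2H)-one | O=C1CC[C@H](C(C)(C)O[Si](C)(C)C(C)(C)C)Oc2cc(OCOCC[Si](C)(C)C)ccc12 | intermediate
10 | 1-acetyl-1H-benzotriazole | CC(=O)n1nnc2ccccc21 | starting material
11 | (2R)-4-acetyl-2-[2-(TBS-oxy)propan-2-yl]-8-(SEM-oxy)-3,4-dihydro-1-benzoxepin-5(2H)-one (C4 epimers and enol forms) | CC(=O)C1C[C@H](C(C)(C)O[Si](C)(C)C(C)(C)C)Oc2cc(OCOCC[Si](C)(C)C)ccc2C1=O | intermediate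
12 | diethyl oxalate | CCOC(=O)C(=O)OCC | starting material
13 | ethyl 2,4-dioxo-4-{(2R)-5-oxo-2-[2-(TBS-oxy)propan-2-yl]-8-(SEM-oxy)-2,3,4,5-tetrahydro-1-benzoxepin-4-yl}butanoate (enol tautomers) | CCOC(=O)C(=O)CC(=O)C1C[C@H](C(C)(C)O[Si](C)(C)C(C)(C)C)Oc2cc(OCOCC[Si](C)(C)C)ccc2C1=O | intermediate
14 | core P with CO2Et at C8a | CCOC(=O)c1oc3c(c(=O)c1)C[C@H](C(C)(C)O[Si](C)(C)C(C)(C)C)Oc1cc(OCOCC[Si](C)(C)C)ccc1-3 | intermediate
15 | core P with CO2H at C8a | OC(=O)c1oc3c(c(=O)c1)C[C@H](C(C)(C)O[Si](C)(C)C(C)(C)C)Oc1cc(OCOCC[Si](C)(C)C)ccc1-3 | intermediate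
16 | core P with COCl at C8a | ClC(=O)c1oc3c(c(=O)c1)C[C@H](C(C)(C)O[Si](C)(C)C(C)(C)C)Oc1cc(OCOCC[Si](C)(C)C)ccc1-3 | intermediate
17 | core P with C(=O)CHN2 at C8a | [N-]=[N+]=CC(=O)c1oc3c(c(=O)c1)C[C@H](C(C)(C)O[Si](C)(C)C(C)(C)C)Oc1cc(OCOCC[Si](C)(C)C)ccc1-3 | intermediate
18 | 2-chloro-1,1-dimethoxyethane | COC(CCl)OC | starting material
19 | lithium methoxyacetylide | [Li+].[C-]#COC | intermediate
20 | 1-methoxy-2-(trimethylsilyl)ethyne | COC#C[Si](C)(C)C | intermediate
21 | core P with CH=C=O at C8a (pyranonylketene) | O=C=Cc1oc3c(c(=O)c1)C[C@H](C(C)(C)O[Si](C)(C)C(C)(C)C)Oc1cc(OCOCC[Si](C)(C)C)ccc1-3 | intermediate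
22 | 3-methoxy-2-(trimethylsilyl)cyclobut-2-en-1-one carrying core P (through C8a) at C4 | COC4=C([Si](C)(C)C)C(=O)C4c1oc3c(c(=O)c1)C[C@H](C(C)(C)O[Si](C)(C)C(C)(C)C)Oc1cc(OCOCC[Si](C)(C)C)ccc1-3 | intermediate
23 | core P with CH=C(OMe)–C(SiMe3)=C=O at C8a, ketene carbon chain and pyranone cis across the enol ether double bond | O=C=C([Si](C)(C)C)/C(OC)=C\c1oc3c(c(=O)c1)C[C@H](C(C)(C)O[Si](C)(C)C(C)(C)C)Oc1cc(OCOCC[Si](C)(C)C)ccc1-3 | intermediate
24 | C4a–H keto tautomer of 25 (C5 ketone, C6=C7 and C8=C8a double bonds) | COC1=C([Si](C)(C)C)C(=O)C2C(=O)C3=C(c4ccc(OCOCC[Si](C)(C)C)cc4O[C@@H](C(C)(C)O[Si](C)(C)C(C)(C)C)C3)OC2=C1 | intermediate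
25 | 5-hydroxy-7-methoxy-6-(trimethylsilyl)chromone fused at C2/C3 to the (R)-oxepine and ring B (TBS-oxy, 4′-SEM-oxy) | COc1cc2oc3c(c(=O)c2c(O)c1[Si](C)(C)C)C[C@H](C(C)(C)O[Si](C)(C)C(C)(C)C)Oc1cc(OCOCC[Si](C)(C)C)ccc1-3 | intermediate
26 | 6-iodo analogue of 25 | COc1cc2oc3c(c(=O)c2c(O)c1I)C[C@H](C(C)(C)O[Si](C)(C)C(C)(C)C)Oc1cc(OCOCC[Si](C)(C)C)ccc1-3 | intermediate
27 | (E)-3-methylbut-1-enylboronic acid pinacol ester | CC(C)/C=C/B1OC(C)(C)C(C)(C)O1 | starting material
28 | target with TBS on the tertiary alcohol and SEM on the ring B phenol | COc1cc2oc3c(c(=O)c2c(O)c1/C=C/C(C)C)C[C@H](C(C)(C)O[Si](C)(C)C(C)(C)C)Oc1cc(OCOCC[Si](C)(C)C)ccc1-3 | intermediate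
29 | CNP0216454.1 | COc1cc2oc3c(c(=O)c2c(O)c1/C=C/C(C)C)C[C@H](C(C)(C)O)Oc1cc(O)ccc1-3 | target

## Step count

Total: 16 steps. Longest linear sequence: 15 steps (steps 1–11 and 13–16); step 12 is a one-step branch.

## Steps most likely to fail

**Step 13 (benzannulation).** The excited diazoketone or its carbene may be diverted from the 1,2-shift, the ketene may dimerise before the alkyne captures it, or the closure onto C4a may lag so that material stays at the cyclobutenone stage. Fallback, from 17 back to 25: the ketene is made without light and at low standing concentration, and the cyclobutenone is isolated. Diazoketone 17 is homologated by Wolff rearrangement in wet THF with catalytic PhCO2Ag and Et3N (Arndt–Eistert) to the pyranonylacetic acid F1. Me2C=C(Cl)NMe2 converts it into the acid chloride F2. F2 is added slowly to Et3N and excess alkyne 20 in CH2Cl2, so that dehydrochlorination releases ketene 21 in the presence of its trap. Cyclobutenone 22 is isolated and heated in toluene at 110 °C, which should give 25 through 23 and 24.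

**Step 11 (diazoketone formation).** The diazoalkane may add as a 1,3-dipole across the electron-poor C4a=C8a double bond of the acyl pyranone instead of being acylated. Fallback, from 16 back to 17: the diazo group is installed by diazo transfer to a methyl ketone. Acid chloride 16 is coupled with Me4Sn under Pd(PPh3)4 (acyl Stille coupling) to the C8a methyl ketone F3. Its lithium enolate (LiN(SiMe3)2, THF, −78 °C) is acylated with 2,2,2-trifluoroethyl trifluoroacetate to the trifluoroacetyl diketone F4. Methanesulfonyl azide with Et3N and water in MeCN then transfers the diazo group with loss of the trifluoroacetyl group (detrifluoroacetylative diazo transfer) to give 17.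

**Step 14 (iododesilylation).** Electrophilic iodine may attack C8 or C5′ of ring B in competition with ipso substitution at C6, or chlorosilane-derived acid may erode the silyl ether. Fallback, from 17 and 19 back to 28: the side chain comes in with the alkyne, so no halogenation or cross-coupling on the tetracycle is needed. Takai olefination of isobutyraldehyde (CHI3, CrCl2, THF) gives (E)-1-iodo-3-methylbut-1-ene F5. Acetylide 19, made as in step 12, is transmetalated with ZnCl2 to chloro(methoxyethynyl)zinc F6 and coupled with F5 under Pd(PPh3)4 (Negishi coupling) to (E)-1-methoxy-5-methylhex-3-en-1-yne F7. Benzannulation of 17 with F7 under the conditions of step 13 should pass through ketene 21, the alkenyl cyclobutenone F8, the dienylketene F9 and the dienone F10 and give 28 directly.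

## Further compounds

F1 | step 13 | core P with CH2CO2H at C8a | OC(=O)Cc1oc3c(c(=O)c1)C[C@H](C(C)(C)O[Si](C)(C)C(C)(C)C)Oc1cc(OCOCC[Si](C)(C)C)ccc1-3
F2 | step 13 | core P with CH2COCl at C8a | ClC(=O)Cc1oc3c(c(=O)c1)C[C@H](C(C)(C)O[Si](C)(C)C(C)(C)C)Oc1cc(OCOCC[Si](C)(C)C)ccc1-3
F3 | step 11 | core P with C(=O)CH3 at C8a | CC(=O)c1oc3c(c(=O)c1)C[C@H](C(C)(C)O[Si](C)(C)C(C)(C)C)Oc1cc(OCOCC[Si](C)(C)C)ccc1-3
F4 | step 11 | core P with C(=O)CH2C(=O)CF3 at C8a | FC(F)(F)C(=O)CC(=O)c1oc3c(c(=O)c1)C[C@H](C(C)(C)O[Si](C)(C)C(C)(C)C)Oc1cc(OCOCC[Si](C)(C)C)ccc1-3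
F5 | step 14 | (E)-1-iodo-3-methylbut-1-ene | CC(C)/C=C/I
F6 | step 14 | chloro(methoxyethynyl)zinc | COC#C[Zn]Cl
F7 | step 14 | (E)-1-methoxy-5-methylhex-3-en-1-yne | COC#C/C=C/C(C)C
F8 | step 14 | 3-methoxy-2-[(E)-3-methylbut-1-enyl]cyclobut-2-en-1-one carrying core P (through C8a) at C4 | COC4=C(/C=C/C(C)C)C(=O)C4c1oc3c(c(=O)c1)C[C@H](C(C)(C)O[Si](C)(C)C(C)(C)C)Oc1cc(OCOCC[Si](C)(C)C)ccc1-3
F9 | step 14 | core P with CH=C(OMe)–C[(E)-CH=CH–CH(CH3)2]=C=O at C8a | O=C=C(/C=C/C(C)C)/C(OC)=C\c1oc3c(c(=O)c1)C[C@H](C(C)(C)O[Si](C)(C)C(C)(C)C)Oc1cc(OCOCC[Si](C)(C)C)ccc1-3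
F10 | step 14 | C4a–H keto tautomer of 28 | COC1=C(/C=C/C(C)C)C(=O)C2C(=O)C3=C(c4ccc(OCOCC[Si](C)(C)C)cc4O[C@@H](C(C)(C)O[Si](C)(C)C(C)(C)C)C3)OC2=C1
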